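The data are calculated for an exercise; scatter was added.

I start with an easy step: X is the limiting reagent, because J stands at 1.80 equiv per X. So I keep a ledger of the X charged to this flask, which is the flask of the elm run.

all flasks: X 20 mM; temperature 100 °C

| flask | J | G | remark | time |
|---|---|---|---|---|
| elm | 1.8 equiv | 2 mM | the very flask that is asked about, followed so far |  |
| flask | 1.80 equiv | 2.00 mM |  | 20 h |

elm run (percent of the X charged): time / h: Q / % = 0.833: 37; 2.50: 62; 5.00: 76; 6.00: 74; 10.0: 79; 12.0: 82; 15.0: 87

(scatter of a reading: 2 percentage points)

- theta: change nothing and wait 6.0 h more
- zeta: at 20 h raise the temperature by 10 K, then wait 6.0 h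
- epsilon: at 20 h add J, 100% of the amount charged, then wait 6.0 h
- eta: at 20 h take out 90% of the Q then present, then wait 6.0 h

* Q, in percent of the X first charged, at 20 h
* what to do for the largest gain in Q; "none" if nothing gains more than 2 percentage points (theta / zeta / epsilon / eta / none)
* Q present, with what was taken out counted in, in percent of the X first charged, after theta
* Q present, with what was taken out counted in, in percent of the X first charged, after epsilon

- Q that was removed still counts
- the earlier runs do not show what temperature does; that part of a forecast is a guess
- additions bring no volume worth counting

X was not read, so I assume that its rate is first order in X and in J, with one J taken per X. J falls while X is used, so I reckon the decay of X as pseudo-first-order with J held at a floor, and that makes the reckoning a bound. On that assumption J keeps at least its excess, 44.4% of its charge.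

The first reading gives an early constant of at least 0.555 h⁻¹, since Q counts no more than the X gone. With J at its floor, that becomes 2.81 h: the floor half-life, the longest time X takes to halve on this assumption.

Now the ledger, in my own reckoning. First entry: X still free at 20 h is 7.12 floor half-lives old, so it stands under 0.722%. Second entry: Q averages 82.7% over the readings from 10.0 h on, and I commit to about that. Third entry: about 16.6% closes the books as X neither free nor read as Q.

An option can turn into Q no more X than is free, and that ceiling is below the margin of 2 percentage points. So I answer none, with theta and epsilon both staying near 82.7%.

The forecast differs: now 91%, theta 94%, epsilon 95.5%, best zeta. It reasons that “something is decaying or inhibiting”.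

The flask gives 82.8%, and the best choice is none, with the gain of zeta at 0.096 points. X free at 20.0 h is 0.115%, while the forecast's now asks for 8.2 points more Q than the flask holds. Put the floor half-life on that X: the further 6.0 h is 2.14 floor half-lives, which takes 0.089 points of X, and theta gains 0.084 points.

    X + J → Q (k = 0.274 M⁻¹ min⁻¹, Ea = 66.0 kJ mol⁻¹)
    X + 2 J → D (k = 1.14 M⁻² min⁻¹, Ea = 66.0 kJ mol⁻¹)
    X + G → E (k = 0.710 M⁻¹ min⁻¹, Ea = 90.0 kJ mol⁻¹)
    (constants at 100 °C)

The neighbour flask with 8.0 mM of G has the same X and J, so with the early constant carried over, its floor half-life of 2.81 h puts free X under 0.722% at 20 h. Computed, that neighbour holds 0% of X and gives 64.3% of Q.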